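The cyclohexene ring of the target has a tertiary carbinol carbon and, 1,4 to it, the spiro carbon that carries a lactone C=O. They are linked on one side by the acetyl-bearing C=C and on the other by CH2–CH: the imprint of a 2-pyrone that has added an alkene. The key step is therefore a dearomatizing intramolecular Diels–Alder reaction of 4-acetyl-2-pyrone 25, whose C6 chain ends in a vinyl group; it closes the cyclohexene and the seven-membered ring of the hydroxylated half at once. The CO2 bridge is kept: desilylation lets the neighbouring secondary alcohol translactonize, which frees the tertiary OH and forms the spiro γ-lactone. Enyne metathesis then builds the second cycloheptene with its dienone.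

Key step: step 15

Remark on the chemistry: the catalyst antipodes named in steps 1, 2 and 7 are assumed to give the configurations shown; where the sense of induction is the opposite, the enantiomeric ligand is used.

Step 1
Reactants: 1 crotonaldehyde; 2 ethynyltri(propan-2-yl)silane
Product: 3 (3R)-3-methyl-5-silylpent-4-ynal
Conditions: [Rh(OAc)(C2H4)2]2 (cat.), (S)-DTBM-SEGPHOS (cat.), MeOH, 40 °C
Reagents that add atoms: none
Why: Rhodium-catalysed asymmetric conjugate alkynylation of an enal, in which the bulky silyl group suppresses alkyne dimerization and the chiral bisphosphine–rhodium alkynyl species selects the enal face, setting C3 as R.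

Step 2
Reactants: 3 alkynyl aldehyde; 4 methyl propiolate
Product: 5 (4S,6R)-hydroxy diynoate
Conditions: Me2Zn (3 equiv), (R,R)-ProPhenol (cat.), Ph3PO (cat.), toluene, 4 °C; aq. NH4Cl
Reagents that add atoms: none
Why: Zinc–ProPhenol-catalysed asymmetric addition of a zinc alkynoate to an aldehyde, in which the catalyst overrides the remote methyl stereocentre and sets the carbinol as S.

Step 3
Reactants: 5 hydroxy diynoate
Product: 7 β-allyl butenolide, via Z-hydroxy-enoate 6 (not isolated)
Conditions: CH2=CHCH2MgBr (3.2 equiv), CuBr·SMe2 (1.6 equiv), THF, −78 °C; aq. NH4Cl; then TsOH (cat.), CH2Cl2, rt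
Reagents that add atoms: allylmagnesium bromide C=CC[Mg]Br
Why: syn-Carbocupration of the ynoate places the allyl group on the β-carbon and leaves the ester cis to the carbinol, so lactonization to the butenolide should follow without touching the stereocentres.

Step 4
Reactants: 7 β-allyl butenolide
Product: 8 cis-4-allyl-5-alkyl γ-lactone
Conditions: Cu(OAc)2·H2O (cat.), 1,2-bis(diphenylphosphino)benzene (cat.), (EtO)2MeSiH, t-BuOH, toluene, 0 °C to rt
Reagents that add atoms: none
Why: Copper hydride conjugate reduction delivers hydride to the β-carbon from the face opposite the γ-side chain, so allyl and side chain end up cis (C4 = S), while the isolated alkene and the hindered silyl alkyne are not reduced.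

Step 5
Reactants: 8 cis lactone
Product: 9 α-acetyl lactone
Conditions: LiN(iPr)2 (1.2 equiv), THF, −78 °C; N-methoxy-N-methylacetamide, −78 to 0 °C; aq. NH4Cl
Reagents that add atoms: N-methoxy-N-methylacetamide CC(=O)N(C)OC
Why: Claisen-type C-acylation of the lactone enolate with a Weinreb amide, whose stable tetrahedral adduct prevents over-reaction; the new α-centre is enolizable and later becomes sp2.

Step 6
Reactants: 10 tert-butyl methacrylate
Product: 11 tert-butyl (2S)-2-methyl-4-oxobutanoate
Conditions: Rh(acac)(CO)2 (cat.), C2-symmetric 1,2-bis(tert-butylmethylphosphino)benzene (cat., whichever antipode leads to the 2S product), CO/H2 (1:5, 10 bar), toluene, 100 °C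
Reagents that add atoms: carbon monoxide [C-]#[O+]
Why: Rhodium-catalysed asymmetric hydroformylation of a 1,1-disubstituted acrylate gives the linear aldehyde, and the enantioface-selective hydride insertion sets C2 as S.

Step 7
Reactants: 11 aldehyde ester; 4 methyl propiolate
Product: 12 (2S,4R)-hydroxy ynedioate
Conditions: Me2Zn (3 equiv), (S,S)-ProPhenol (cat.), Ph3PO (cat.), toluene, 4 °C; aq. NH4Cl
Reagents that add atoms: none
Why: Zinc–ProPhenol-catalysed asymmetric alkynylation as in step 2 with the antipodal ligand sets the carbinol as R, and the hindered tert-butyl ester does not lactonize.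

Step 8
Reactants: 12 hydroxy ynedioate
Product: 14 γ-substituted butenolide, via Z-enoate 13 (not isolated)
Conditions: H2 (1 atm), Pd/CaCO3 poisoned with Pb(OAc)2, quinoline, EtOAc, rt; then pyridinium p-toluenesulfonate (cat.), rt
Reagents that add atoms: none
Why: Lindlar semihydrogenation gives the Z-enoate, whose hydroxyl closes onto the methyl ester to the butenolide with the carbinol configuration unchanged.

Step 9
Reactants: 14 butenolide
Product: 16 trans,trans-trisubstituted lactone, via bromomagnesium enolate 15 (not isolated)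
Conditions: CH2=CHCH2MgBr (2.2 equiv), CuBr·SMe2 (1.1 equiv), THF, −78 °C; then iPr3SiOCH2Cl, DMPU, −78 to −20 °C; aq. NH4Cl
Reagents that add atoms: allylmagnesium bromide C=CC[Mg]Br; (triisopropylsiloxy)methyl chloride ClCO[Si](C(C)C)(C(C)C)C(C)C
Why: Tandem cuprate conjugate addition and enolate alkylation, in which allyl adds anti to the γ-substituent (C3 = S) and the chloromethyl ether then enters anti to the new allyl group (C4 = R), leaving a silyl-protected CH2O group as the masked methylene.

Step 10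
Reactants: 16 tert-butyl ester lactone
Product: 17 carboxylic acid
Conditions: CF3CO2H, CH2Cl2, 0 °C
Reagents that add atoms: none
Why: Acidolysis of the tert-butyl ester by loss of isobutene should leave the lactone and the robust primary triisopropylsilyl ether intact under brief cold treatment.

Step 11
Reactants: 17 carboxylic acid; 9 α-acetyl lactone
Product: 20 4-hydroxy-2-pyrone diol, via acyl imidazolide 18 (not isolated), via triketide 19 (not isolated)
Conditions: 17, 1,1'-carbonyldiimidazole, THF, rt; added to the dianion of 9 [LiN(iPr)2 (3.2 equiv), THF, −78 to −40 °C], −78 to −30 °C; AcOH; then DBU, toluene, 40 °C; aq. citric acid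
Reagents that add atoms: none
Why: γ-Acylation of a β-keto lactone dianion (Claisen type) gives a 3,5-dioxoacyl lactone, and DBU then lets the enol oxygen attack the lactone carbonyl so that the γ-lactone is exchanged for the 4-hydroxy-2-pyrone (driven by the acidity of the hydroxypyrone), freeing the secondary alcohol without touching a stereocentre.

Step 12
Reactants: 20 hydroxypyrone diol
Product: 22 mono-silyl ether, via bis-silyl ether 21 (not isolated)
Conditions: t-BuMe2SiOTf (2.5 equiv), 2,6-lutidine, CH2Cl2, −78 to 0 °C; aq. citric acid, THF, rt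
Reagents that add atoms: tert-butyldimethylsilyl trifluoromethanesulfonate CC(C)(C)[Si](C)(C)OS(=O)(=O)C(F)(F)F
Why: Silylation protects the secondary alcohol so that it cannot reopen the pyrone, while the pyronyl silyl ether, a vinylogous silyl ester, should hydrolyse on the mildly acidic work-up.

Step 13
Reactants: 22 4-hydroxypyrone
Product: 23 pyronyl triflate
Conditions: (CF3SO2)2O, pyridine, CH2Cl2, −78 to 0 °C
Reagents that add atoms: trifluoromethanesulfonic anhydride O=S(=O)(OS(=O)(=O)C(F)(F)F)C(F)(F)F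
Why: O-Sulfonylation of the acidic vinylogous acid gives the 4-pyronyl triflate as a cross-coupling handle.

Step 14
Reactants: 23 pyronyl triflate
Product: 25 4-acetyl-2-pyrone, via ethoxyvinyl pyrone 24 (not isolated)
Conditions: Bu3SnC(OEt)=CH2, Pd(PPh3)4 (cat.), LiCl, CuI (cat.), 1,4-dioxane, 60 °C; then 1 M HCl, THF, 0 °C
Reagents that add atoms: tributyl(1-ethoxyvinyl)stannane CCCC[Sn](CCCC)(CCCC)C(=C)OCC; water O
Why: Stille coupling of the pyronyl triflate with an acetyl anion equivalent followed by mild enol ether hydrolysis installs the acetyl group, with the silyl ethers surviving the brief cold acid.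

Step 15
Reactants: 25 4-acetyl-2-pyrone
Product: 26 bridged-lactone cycloadduct
Conditions: CH2Cl2 (0.01 M), 2,6-di-tert-butyl-4-methylphenol (cat.), 14 kbar, 50 °C
Reagents that add atoms: none
Why: Concerted inverse-electron-demand [4+2] cycloaddition in which the 2-pyrone is an electron-poor, s-cis-locked diene (C3=C4–C5=C6, activated by the ring carbonyl and the 4-acetyl group) and the tethered vinyl group is the dienophile, with high pressure supplying the acceleration so that the adduct forms below the temperature of CO2 extrusion. The closest known reaction type is the intramolecular Diels–Alder reaction of 2-pyrones bearing an alkenyl side chain, which gives isolable 2-oxabicyclo[2.2.2]oct-5-en-3-ones. The cyclohexene ring closes by the cycloaddition itself (pyrone C3 to the vinyl CH2, pyrone C6 to the vinyl CH), and the seven-membered ring closes in the fused mode of a type 1 intramolecular cycloaddition because the five-atom tether joins C6 to the internal vinyl carbon. The two bridgeheads are set together by suprafacial addition across the diene, which forces the lactone oxygen and the lactone carbonyl onto the same face; the pyrone face is chosen by the tether, whose methyl-bearing stereocentre and trans-fused butyrolactone should favour a chair-like seven-membered transition state with the methyl group and both lactone bonds equatorial and the chain folded over the C5–H edge of the pyrone, and this endo arrangement also fixes the ring-fusion CH (H syn to the lactone bridge). Regioselectivity (fused, not bridged) follows from the tether length, and chemoselectivity from the substrate: the lactone α-position carries CH2OSi instead of a methylene, the allyl group on the C3 side chain cannot reach C6, and the triisopropylsilyl alkyne is too hindered to add.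

Step 16
Reactants: 26 bridged-lactone cycloadduct
Product: 28 spiro-lactone diol, via desilylated bridged lactone 27 (not isolated)
Conditions: Bu4NF (6 equiv), THF, 0 °C to rt; aq. NH4Cl
Reagents that add atoms: none
Why: Fluoride removes the two O-silyl groups and the alkynyl silyl group, and the freed secondary alkoxide attacks the bridged lactone carbonyl (5-exo-trig transacylation) to give the spiro γ-lactone and release the tertiary alcohol, an acyl transfer that touches no stereocentre.

Step 17
Reactants: 28 spiro-lactone diol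
Product: 30 α-methylene lactone enyne, via primary mesylate 29 (not isolated)
Conditions: MeSO2Cl (1.1 equiv), Et3N, CH2Cl2, −20 °C; then DBU, 0 °C to rt
Reagents that add atoms: none
Why: The primary alcohol is mesylated selectively in the presence of the hindered tertiary alcohol, and E1cB elimination from the lactone α-position then unveils the exocyclic methylene.

Step 18
Reactants: 30 α-methylene lactone enyne
Product: 32 target CNP0168949.6, via vinylcycloheptene 31 (not isolated)
Conditions: methyl vinyl ketone (10 equiv), second-generation Grubbs catalyst (10 mol%), CH2Cl2, 40 °C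
Reagents that add atoms: methyl vinyl ketone C=CC(C)=O
Why: Domino ring-closing enyne metathesis and cross-metathesis, in which the allyl-derived ruthenium carbene closes onto the terminal alkyne to the 1-vinylcycloheptene and the vinyl group then exchanges with methyl vinyl ketone to the E-dienone, while the electron-poor 1,1-disubstituted methylene lactone and the trisubstituted enone should stay inert.

Compound list
1 | (E)-but-2-enal (crotonaldehyde) | C/C=C/C=O | starting material
2 | ethynyltri(propan-2-yl)silane | C#C[Si](C(C)C)(C(C)C)C(C)C | starting material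
3 | (3R)-3-methyl-5-[tri(propan-2-yl)silyl]pent-4-ynal | O=CC[C@@H](C)C#C[Si](C(C)C)(C(C)C)C(C)C | intermediate
4 | methyl prop-2-ynoate | C#CC(=O)OC | starting material
5 | methyl (4S,6R)-4-hydroxy-6-methyl-8-[tri(propan-2-yl)silyl]octa-2,7-diynoate | COC(=O)C#C[C@@H](O)C[C@@H](C)C#C[Si](C(C)C)(C(C)C)C(C)C | intermediate
6 | methyl (2Z,4S,6R)-4-hydroxy-6-methyl-3-(prop-2-en-1-yl)-8-[tri(propan-2-yl)silyl]oct-2-en-7-ynoate | COC(=O)/C=C(/CC=C)[C@@H](O)C[C@@H](C)C#C[Si](C(C)C)(C(C)C)C(C)C | intermediate
7 | (5S)-5-{(2R)-2-methyl-4-[tri(propan-2-yl)silyl]but-3-yn-1-yl}-4-(prop-2-en-1-yl)furan-2(5H)-one | C=CCC1=CC(=O)O[C@H]1C[C@@H](C)C#C[Si](C(C)C)(C(C)C)C(C)C | intermediate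
8 | (4S,5S)-5-{(2R)-2-methyl-4-[tri(propan-2-yl)silyl]but-3-yn-1-yl}-4-(prop-2-en-1-yl)oxolan-2-one (allyl and side chain cis) | C=CC[C@H]1CC(=O)O[C@H]1C[C@@H](C)C#C[Si](C(C)C)(C(C)C)C(C)C | intermediate
9 | (4S,5S)-3-acetyl-5-{(2R)-2-methyl-4-[tri(propan-2-yl)silyl]but-3-yn-1-yl}-4-(prop-2-en-1-yl)oxolan-2-one (C3 epimers and enol form) | C=CC[C@H]1C(C(C)=O)C(=O)O[C@H]1C[C@@H](C)C#C[Si](C(C)C)(C(C)C)C(C)C | intermediate
10 | tert-butyl 2-methylprop-2-enoate | CC(=C)C(=O)OC(C)(C)C | starting material
11 | tert-butyl (2S)-2-methyl-4-oxobutanoate | O=CC[C@H](C)C(=O)OC(C)(C)C | intermediate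
12 | 1-tert-butyl 7-methyl (2S,4R)-4-hydroxy-2-methylhept-5-ynedioate | COC(=O)C#C[C@H](O)C[C@H](C)C(=O)OC(C)(C)C | intermediate
13 | 1-tert-butyl 7-methyl (2S,4R,5Z)-4-hydroxy-2-methylhept-5-enedioate | COC(=O)/C=C\[C@H](O)C[C@H](C)C(=O)OC(C)(C)C | intermediate
14 | tert-butyl (2S)-2-methyl-3-[(2R)-5-oxo-2,5-dihydrofuran-2-yl]propanoate | O=C1C=C[C@@H](C[C@H](C)C(=O)OC(C)(C)C)O1 | intermediate
15 | bromo{[(4S,5R)-5-[(2S)-3-tert-butoxy-2-methyl-3-oxopropyl]-4-(prop-2-en-1-yl)-4,5-dihydrofuran-2-yl]oxy}magnesium (enolate of the trans allyl lactone) | Br[Mg]OC1=C[C@H](CC=C)[C@@H](C[C@H](C)C(=O)OC(C)(C)C)O1 | intermediate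
16 | tert-butyl (2S)-2-methyl-3-[(2R,3S,4R)-5-oxo-3-(prop-2-en-1-yl)-4-({[tri(propan-2-yl)silyl]oxy}methyl)oxolan-2-yl]propanoate | O=C1O[C@H](C[C@H](C)C(=O)OC(C)(C)C)[C@@H](CC=C)[C@@H]1CO[Si](C(C)C)(C(C)C)C(C)C | intermediate
17 | (2S)-2-methyl-3-[(2R,3S,4R)-5-oxo-3-(prop-2-en-1-yl)-4-({[tri(propan-2-yl)silyl]oxy}methyl)oxolan-2-yl]propanoic acid | O=C1O[C@H](C[C@H](C)C(=O)O)[C@@H](CC=C)[C@@H]1CO[Si](C(C)C)(C(C)C)C(C)C | intermediate
18 | (3R,4S,5R)-5-[(2S)-3-(1H-imidazol-1-yl)-2-methyl-3-oxopropyl]-4-(prop-2-en-1-yl)-3-({[tri(propan-2-yl)silyl]oxy}methyl)oxolan-2-one | O=C1O[C@H](C[C@H](C)C(=O)n2ccnc2)[C@@H](CC=C)[C@@H]1CO[Si](C(C)C)(C(C)C)C(C)C | intermediate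
19 | (4S,5S)-3-{(4S)-4-methyl-1,3-dioxo-5-[(2R,3S,4R)-5-oxo-3-(prop-2-en-1-yl)-4-({[tri(propan-2-yl)silyl]oxy}methyl)oxolan-2-yl]pentyl}-5-{(2R)-2-methyl-4-[tri(propan-2-yl)silyl]but-3-yn-1-yl}-4-(prop-2-en-1-yl)oxolan-2-one (enol tautomers) | C=CC[C@H]1C(C(=O)CC(=O)[C@@H](C)C[C@H]2OC(=O)[C@@H](CO[Si](C(C)C)(C(C)C)C(C)C)[C@@H]2CC=C)C(=O)O[C@H]1C[C@@H](C)C#C[Si](C(C)C)(C(C)C)C(C)C | intermediate
20 | 4-hydroxy-3-{(4S,5S,7R)-5-hydroxy-7-methyl-9-[tri(propan-2-yl)silyl]non-1-en-8-yn-4-yl}-6-{(2S)-1-[(2R,3S,4R)-5-oxo-3-(prop-2-en-1-yl)-4-({[tri(propan-2-yl)silyl]oxy}methyl)oxolan-2-yl]propan-2-yl}-2H-pyran-2-one | O=C1OC([C@@H](C)C[C@H]2OC(=O)[C@@H](CO[Si](C(C)C)(C(C)C)C(C)C)[C@@H]2CC=C)=CC(O)=C1[C@H](CC=C)[C@@H](O)C[C@@H](C)C#C[Si](C(C)C)(C(C)C)C(C)C | intermediate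
21 | bis(tert-butyldimethylsilyl) ether of 20 (silyl on the pyrone 4-oxygen and on the side-chain carbinol oxygen) | O=C1OC([C@@H](C)C[C@H]2OC(=O)[C@@H](CO[Si](C(C)C)(C(C)C)C(C)C)[C@@H]2CC=C)=CC(O[Si](C)(C)C(C)(C)C)=C1[C@H](CC=C)[C@@H](O[Si](C)(C)C(C)(C)C)C[C@@H](C)C#C[Si](C(C)C)(C(C)C)C(C)C | intermediate
22 | 3-{(4S,5S,7R)-5-[tert-butyl(dimethyl)silyl]oxy-7-methyl-9-[tri(propan-2-yl)silyl]non-1-en-8-yn-4-yl}-4-hydroxy-6-{(2S)-1-[(2R,3S,4R)-5-oxo-3-(prop-2-en-1-yl)-4-({[tri(propan-2-yl)silyl]oxy}methyl)oxolan-2-yl]propan-2-yl}-2H-pyran-2-one | O=C1OC([C@@H](C)C[C@H]2OC(=O)[C@@H](CO[Si](C(C)C)(C(C)C)C(C)C)[C@@H]2CC=C)=CC(O)=C1[C@H](CC=C)[C@@H](O[Si](C)(C)C(C)(C)C)C[C@@H](C)C#C[Si](C(C)C)(C(C)C)C(C)C | intermediate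
23 | 4-trifluoromethanesulfonate of 22 (2-oxo-2H-pyran-4-yl triflate with the same C3 and C6 substituents) | O=C1OC([C@@H](C)C[C@H]2OC(=O)[C@@H](CO[Si](C(C)C)(C(C)C)C(C)C)[C@@H]2CC=C)=CC(OS(=O)(=O)C(F)(F)F)=C1[C@H](CC=C)[C@@H](O[Si](C)(C)C(C)(C)C)C[C@@H](C)C#C[Si](C(C)C)(C(C)C)C(C)C | intermediate
24 | 4-(1-ethoxyethenyl)-2H-pyran-2-one with the C3 and C6 substituents of 22 | O=C1OC([C@@H](C)C[C@H]2OC(=O)[C@@H](CO[Si](C(C)C)(C(C)C)C(C)C)[C@@H]2CC=C)=CC(C(=C)OCC)=C1[C@H](CC=C)[C@@H](O[Si](C)(C)C(C)(C)C)C[C@@H](C)C#C[Si](C(C)C)(C(C)C)C(C)C | intermediate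
25 | 4-acetyl-3-{(4S,5S,7R)-5-[tert-butyl(dimethyl)silyl]oxy-7-methyl-9-[tri(propan-2-yl)silyl]non-1-en-8-yn-4-yl}-6-{(2S)-1-[(2R,3S,4R)-5-oxo-3-(prop-2-en-1-yl)-4-({[tri(propan-2-yl)silyl]oxy}methyl)oxolan-2-yl]propan-2-yl}-2H-pyran-2-one | O=C1OC([C@@H](C)C[C@H]2OC(=O)[C@@H](CO[Si](C(C)C)(C(C)C)C(C)C)[C@@H]2CC=C)=CC(C(C)=O)=C1[C@H](CC=C)[C@@H](O[Si](C)(C)C(C)(C)C)C[C@@H](C)C#C[Si](C(C)C)(C(C)C)C(C)C | intermediate
26 | Diels–Alder adduct of 25: 5-acetyl-2-oxabicyclo[2.2.2]oct-5-en-3-one whose C1 (bonded to O2 and to the CHMe carbon) and C7 (H syn to the O2–C3 bridge) are shared with a cycloheptane trans-fused to the γ-butyrolactone that carries the trans CH2OSi(iPr)3 group; C4 carries the (4S,5S,7R)-5-silyloxy-7-methyl-9-silylnon-1-en-8-yn-4-yl chain | O=C1O[C@@H]2C[C@H](C)[C@@]34OC(=O)[C@@](C[C@@H]3C[C@H]2[C@@H]1CO[Si](C(C)C)(C(C)C)C(C)C)(C(C(C)=O)=C4)[C@H](CC=C)[C@@H](O[Si](C)(C)C(C)(C)C)C[C@@H](C)C#C[Si](C(C)C)(C(C)C)C(C)C | intermediate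
27 | 26 without its three silyl groups (free secondary and primary alcohols, terminal alkyne, bridged lactone intact) | O=C1O[C@@H]2C[C@H](C)[C@@]34OC(=O)[C@@](C[C@@H]3C[C@H]2[C@@H]1CO)(C(C(C)=O)=C4)[C@H](CC=C)[C@@H](O)C[C@@H](C)C#C | intermediate
28 | translactonized diol: cyclohexene with tertiary OH at the ring-fusion carbon and acetyl on the C=C; its spiro carbon is the α-carbon of a γ-lactone bearing cis allyl (β) and (2R)-2-methylbut-3-ynyl (γ) groups; the first lactone carries a trans CH2OH group | O=C1O[C@@H]2C[C@H](C)[C@]3(O)C=C(C(C)=O)[C@]4(C[C@@H]3C[C@H]2[C@@H]1CO)C(=O)O[C@@H](C[C@@H](C)C#C)[C@H]4CC=C | intermediate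
29 | primary methanesulfonate of 28 | O=C1O[C@@H]2C[C@H](C)[C@]3(O)C=C(C(C)=O)[C@]4(C[C@@H]3C[C@H]2[C@@H]1COS(C)(=O)=O)C(=O)O[C@@H](C[C@@H](C)C#C)[C@H]4CC=C | intermediate
30 | α-methylene lactone enyne: 28 with C=CH2 in place of CH–CH2OH on the first lactone | C=C1C(=O)O[C@@H]2C[C@H](C)[C@]3(O)C=C(C(C)=O)[C@]4(C[C@@H]3C[C@@H]12)C(=O)O[C@@H](C[C@@H](C)C#C)[C@H]4CC=C | intermediate
31 | target skeleton with a vinyl group in place of the (E)-3-oxobut-1-enyl group on the second cycloheptene | C=C1C(=O)O[C@@H]2C[C@H](C)[C@]3(O)C=C(C(C)=O)[C@]4(C[C@@H]3C[C@@H]12)C(=O)O[C@H]1C[C@@H](C)C(C=C)=CC[C@H]14 | intermediate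
32 | CNP0168949.6 | C=C1C(=O)O[C@@H]2C[C@H](C)[C@]3(O)C=C(C(C)=O)[C@]4(C[C@@H]3C[C@@H]12)C(=O)O[C@H]1C[C@@H](C)C(/C=C/C(C)=O)=CC[C@H]14 | target

Total step count: 18. Longest linear sequence: 13 steps (steps 1–5 or steps 6–10, then steps 11–18).

Steps most likely to fail

Step 15. The unactivated vinyl group may be too unreactive to close a seven-membered ring, the adduct may lose CO2 if heat has to replace pressure, or the cycloaddition may take place on the other face of the pyrone.

Step 11. The strongly basic dianion may attack the lactone of 17 or deprotonate the acyl donor instead of being acylated, and the translactonization to the pyrone may stay incomplete. The fallback sets out from 9 and 17 and avoids the dianion. Lactone 9 is converted (Me3SiCl, Et3N; then LiN(iPr)2, Me3SiCl) into the 1,3-bis(trimethylsilyloxy)diene F1, and acid 17 into the acid chloride F2 with oxalyl chloride. A Mukaiyama-type γ-acylation of F1 with F2 (CH2Cl2, −78 °C to rt; aqueous work-up) gives triketide 19 under neutral conditions, and DBU cyclizes it to hydroxypyrone 20, where the route is rejoined.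

Step 9. The magnesium enolate may be alkylated too slowly by the chloromethyl ether, so that proton transfer, double alkylation or attack on the tert-butyl ester compete. The fallback sets out from butenolide 14 and separates the two bond formations. Conjugate addition (CH2=CHCH2MgBr, CuBr·SMe2, Me3SiCl; aqueous work-up) gives the trans allyl lactone F3. Its lithium enolate (LiN(iPr)2, −78 °C) undergoes an aldol reaction with gaseous formaldehyde anti to the allyl group to give the hydroxymethyl lactone F4. Silylation with iPr3SiCl and imidazole returns compound 16.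

Further compounds
F1 | step 11 | 1,3-bis(trimethylsilyloxy)diene of 9: 2-trimethylsilyloxy-4,5-dihydrofuran bearing a 1-(trimethylsilyloxy)ethenyl group at C3 | C=CC[C@H]1C(C(=C)O[Si](C)(C)C)=C(O[Si](C)(C)C)O[C@H]1C[C@@H](C)C#C[Si](C(C)C)(C(C)C)C(C)C
F2 | step 11 | acid chloride of 17 | O=C1O[C@H](C[C@H](C)C(Cl)=O)[C@@H](CC=C)[C@@H]1CO[Si](C(C)C)(C(C)C)C(C)C
F3 | step 9 | tert-butyl (2S)-2-methyl-3-[(2R,3S)-5-oxo-3-(prop-2-en-1-yl)oxolan-2-yl]propanoate | O=C1O[C@H](C[C@H](C)C(=O)OC(C)(C)C)[C@@H](CC=C)C1
F4 | step 9 | tert-butyl (2S)-3-[(2R,3S,4R)-4-(hydroxymethyl)-5-oxo-3-(prop-2-en-1-yl)oxolan-2-yl]-2-methylpropanoate | O=C1O[C@H](C[C@H](C)C(=O)OC(C)(C)C)[C@@H](CC=C)[C@@H]1CO
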